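## Retrosynthetic overview

- The target comes from zeylenone by acetylating its only secondary hydroxyl; the tertiary α-ketol OH stays free.
- Zeylenone comes from a 5,6-epoxy-1-hydroxycyclohex-3-en-2-one by anti opening of the allylic oxirane carbon with benzoate. That epoxy enone comes from hydroxyl-directed epoxidation and β-silyloxy elimination of a 1-hydroxy-1-(benzoyloxymethyl)cyclohex-5-en-2-one.
- The six-membered ketol is made by ring expansion of a 1-(benzoyloxyacetyl)cyclopent-2-en-1-ol (α-ketol rearrangement with 1,2-shift of the ring alkenyl carbon). This is the only ring-forming event: the five-membered ring is bought and the six-membered ring is made from it.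
- The cyclopentenyl ketol comes from gold-catalysed oxidative benzoyloxylation of an ethynyl carbinol, made from ethynylmagnesium bromide and silyl-protected (S)-4-hydroxycyclopent-2-en-1-one, which supplies all absolute stereochemistry.

Assumption: (S)-4-hydroxycyclopent-2-en-1-one is bought as the single enantiomer; six-membered intermediates are discussed in the numbering of the target name (C1 carbinol, C2 ketone, C3, C4, C5, C6).

## Route

Step 1
Reactants: 1 (S)-4-hydroxycyclopent-2-en-1-one
Product: 2 (S)-4-{[tert-butyl(dimethyl)silyl]oxy}cyclopent-2-en-1-one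
Conditions: TBSCl, imidazole, CH2Cl2, 0 °C to rt
Reagents that add atoms: tert-butyldimethylsilyl chloride, CC(C)(C)[Si](C)(C)Cl
Why: Standard O-silylation of the secondary alcohol (silyl ether protection); the stereocentre is not touched and the bulky group later directs the addition and serves as the β-leaving group.

Step 2
Reactants: 2 (S)-4-{[tert-butyl(dimethyl)silyl]oxy}cyclopent-2-en-1-one, 3 ethynylmagnesium bromide
Product: 4 (1R,4S)-4-{[tert-butyl(dimethyl)silyl]oxy}-1-ethynylcyclopent-2-en-1-ol (OH cis to OTBS)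
Conditions: HC≡CMgBr, THF, −78 to −30 °C; aq. NH4Cl
Reagents that add atoms: none
Why: Grignard 1,2-alkynylation of the enone carbonyl takes place on the face anti to the 4-silyloxy group, which sets the tertiary carbinol centre as 1R.

Step 3
Reactants: 4 (1R,4S)-4-{[tert-butyl(dimethyl)silyl]oxy}-1-ethynylcyclopent-2-en-1-ol
Product: 5 2-[(1R,4S)-4-{[tert-butyl(dimethyl)silyl]oxy}-1-hydroxycyclopent-2-en-1-yl]-2-oxoethyl benzoate
Conditions: BzOH (2 equiv), 8-methylquinoline N-oxide (1.5 equiv), [(Mor-DalPhos)Au]NTf2 (5 mol %; Mor-DalPhos = di(1-adamantyl)(2-morpholinophenyl)phosphine), PhCl, rt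
Reagents that add atoms: benzoic acid, OC(=O)c1ccccc1; 8-methylquinoline N-oxide, Cc1cccc2ccc[n+]([O-])c12
Why: Gold-catalysed alkyne oxidation with O–H insertion: the N-oxide delivers oxygen to the internal alkyne carbon of the monovalent-gold π-complex and the α-oxo gold carbenoid at the terminal carbon is trapped by benzoic acid (the P,N ligand tempers the carbenoid so intermolecular trapping wins), giving the benzoyloxymethyl ketone with both stereocentres untouched.

Step 4
Reactants: 5 2-[(1R,4S)-4-{[tert-butyl(dimethyl)silyl]oxy}-1-hydroxycyclopent-2-en-1-yl]-2-oxoethyl benzoate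
Product: 6 [(1R,4S)-4-{[tert-butyl(dimethyl)silyl]oxy}-1-hydroxy-6-oxocyclohex-2-en-1-yl]methyl benzoate (tertiary OH cis to OTBS)
Conditions: Sc(OTf)3 (10 mol %), 2,6-di-tert-butylpyridine (20 mol %), 4 Å MS, ClCH2CH2Cl, 23–40 °C, Ar
Reagents that add atoms: none
Why: Proposed new method: an alkenyl-selective, chirality-transferring α-ketol (acyloin) ring expansion of a 1-acylcyclopent-2-en-1-ol. Trivalent scandium chelates the tertiary OH and the ketone oxygen (five-membered chelate, syn-periplanar O–C–C=O), and the side-chain carbonyl, activated further by its α-benzoyloxy group, lies under the ring face where the p-lobe of alkenyl carbon C2 points. C2 therefore shifts suprafacially from C1 to the carbonyl carbon in preference to the CH2 carbon C5 (alkenyl above primary alkyl in migratory aptitude, π-assisted as in semipinacol shifts), with release of cyclopentene strain. The syn chelate places the new carbinol oxygen on the face of the original hydroxyl, so the quaternary centre of 6 is set by 1,2-chirality transfer from C1 of 5. The closest known reaction types are the Lewis-acid-catalysed α-ketol ring expansion of saturated 1-acylcycloalkanols (alkyl migration) and the Lewis-acid-promoted semipinacol 1,2-alkenyl shift.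

Step 5
Reactants: 6 [(1R,4S)-4-{[tert-butyl(dimethyl)silyl]oxy}-1-hydroxy-6-oxocyclohex-2-en-1-yl]methyl benzoate
Product: 7 [(1S,2S,5S,6R)-5-{[tert-butyl(dimethyl)silyl]oxy}-2-hydroxy-3-oxo-7-oxabicyclo[4.1.0]heptan-2-yl]methyl benzoate (oxirane cis to the tertiary OH)
Conditions: VO(acac)2 (5 mol %), t-BuOOH (decane), CH2Cl2, 0 °C to rt
Reagents that add atoms: tert-butyl hydroperoxide, CC(C)(C)OO
Why: Hydroxyl-directed vanadium-catalysed epoxidation of the tertiary allylic alcohol delivers oxygen to the C5=C6 alkene on the face of the C1 hydroxyl, which fixes the C6 oxygen cis to the C1 hydroxyl and prepares C5 for inversion.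

Step 6
Reactants: 7 [(1S,2S,5S,6R)-5-{[tert-butyl(dimethyl)silyl]oxy}-2-hydroxy-3-oxo-7-oxabicyclo[4.1.0]heptan-2-yl]methyl benzoate
Product: 9 zeylenone, via epoxy enone 8 (not isolated)
Conditions: DBU (1.1 equiv), CH2Cl2, 0 °C to rt; then BzOH (3 equiv), 40 °C
Reagents that add atoms: benzoic acid, OC(=O)c1ccccc1
Why: E1cB loss of silanolate from the β-silyloxy ketone gives epoxy enone 8, and the buffered benzoate then opens the oxirane by SN2 attack at the allylic carbon C5 (C6 is neopentyl-like and shielded) anti to the oxygen, giving the 5R benzoate trans to the 6S hydroxyl, which stays cis to the C1 hydroxyl.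

Step 7
Reactants: 9 zeylenone, [(1S,5R,6S)-5-(benzoyloxy)-1,6-dihydroxy-2-oxocyclohex-3-en-1-yl]methyl benzoate
Product: 10 2-O-acetylzeylenone, [(1S,5R,6S)-6-(acetyloxy)-5-(benzoyloxy)-1-hydroxy-2-oxocyclohex-3-en-1-yl]methyl benzoate
Conditions: Ac2O (1.5 equiv), pyridine, CH2Cl2, 0 °C to rt
Reagents that add atoms: acetic anhydride, CC(=O)OC(C)=O
Why: Esterification of the secondary hydroxyl only; the hindered tertiary α-ketol hydroxyl does not acylate without DMAP or heat, and no stereocentre is affected.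

## Compound list

1 | (S)-4-hydroxycyclopent-2-en-1-one | O=C1C=C[C@@H](O)C1 | starting material
2 | (S)-4-{[tert-butyl(dimethyl)silyl]oxy}cyclopent-2-en-1-one | O=C1C=C[C@@H](O[Si](C)(C)C(C)(C)C)C1 | intermediate
3 | ethynylmagnesium bromide | C#C[Mg]Br | starting material
4 | (1R,4S)-4-{[tert-butyl(dimethyl)silyl]oxy}-1-ethynylcyclopent-2-en-1-ol | C#C[C@]1(O)C=C[C@@H](O[Si](C)(C)C(C)(C)C)C1 | intermediate
5 | 2-[(1R,4S)-4-{[tert-butyl(dimethyl)silyl]oxy}-1-hydroxycyclopent-2-en-1-yl]-2-oxoethyl benzoate | O=C(COC(=O)c1ccccc1)[C@]1(O)C=C[C@@H](O[Si](C)(C)C(C)(C)C)C1 | intermediate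
6 | [(1R,4S)-4-{[tert-butyl(dimethyl)silyl]oxy}-1-hydroxy-6-oxocyclohex-2-en-1-yl]methyl benzoate | O=C1C[C@H](O[Si](C)(C)C(C)(C)C)C=C[C@@]1(O)COC(=O)c1ccccc1 | intermediate
7 | [(1S,2S,5S,6R)-5-{[tert-butyl(dimethyl)silyl]oxy}-2-hydroxy-3-oxo-7-oxabicyclo[4.1.0]heptan-2-yl]methyl benzoate | O=C1C[C@H](O[Si](C)(C)C(C)(C)C)[C@@H]2O[C@@H]2[C@@]1(O)COC(=O)c1ccccc1 | intermediate
8 | [(1S,2S,6S)-2-hydroxy-3-oxo-7-oxabicyclo[4.1.0]hept-4-en-2-yl]methyl benzoate | O=C1C=C[C@@H]2O[C@@H]2[C@@]1(O)COC(=O)c1ccccc1 | intermediate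
9 | zeylenone, [(1S,5R,6S)-5-(benzoyloxy)-1,6-dihydroxy-2-oxocyclohex-3-en-1-yl]methyl benzoate | O[C@H]1[C@H](OC(=O)c2ccccc2)C=CC(=O)[C@]1(O)COC(=O)c1ccccc1 | intermediate
10 | 2-O-acetylzeylenone, [(1S,5R,6S)-6-(acetyloxy)-5-(benzoyloxy)-1-hydroxy-2-oxocyclohex-3-en-1-yl]methyl benzoate | CC(=O)O[C@H]1[C@H](OC(=O)c2ccccc2)C=CC(=O)[C@]1(O)COC(=O)c1ccccc1 | target

## Step count

Total steps: 7. Longest linear sequence: 7 steps (1 to 10).

## Steps most likely to fail, and fallbacks

**Step 3 (gold oxidation on a free tertiary, allylic and propargylic alcohol).** The carbinol may ionise, or the carbenoid may be trapped internally by the tertiary OH. The fallback sets out from 2 and comes back at 5 without any alkyne. 1-Ethoxyvinyllithium (ethyl vinyl ether, t-BuLi, THF, −78 °C) adds to 2 anti to the silyloxy group to give (1R,4S)-4-{[tert-butyl(dimethyl)silyl]oxy}-1-(1-ethoxyethenyl)cyclopent-2-en-1-ol F1. Cold dilute aqueous HCl in THF hydrolyses the enol ether to the methyl ketone 1-[(1R,4S)-4-{[tert-butyl(dimethyl)silyl]oxy}-1-hydroxycyclopent-2-en-1-yl]ethan-1-one F2. F2 is then α-benzoyloxylated at its only enolisable position by the known hypoiodite-catalysed oxidative coupling with benzoic acid (Bu4NI cat., t-BuOOH, BzOH, EtOAc, 60 °C) to give 5.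

**Step 4 (the proposed ring expansion).** The risks are competing shift of the CH2 carbon (which leads to the conjugated, thermodynamically preferred regioisomer), erosion of the face transfer, and premature loss of silanol. The fallback uses known chemistry, sets out from 5 and comes back at 6.
- NaBH4/CeCl3 in MeOH reduces the side-chain ketone to the diol 2-hydroxy-2-[(1R,4S)-4-{[tert-butyl(dimethyl)silyl]oxy}-1-hydroxycyclopent-2-en-1-yl]ethyl benzoate F3. Both carbinol epimers are usable.
- MsCl/Et3N mesylates only the secondary hydroxyl, giving the mesylate F4.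
- Et3Al in CH2Cl2 at −78 °C triggers the known semipinacol 1,2-alkenyl shift of a β-mesyloxy alcohol (alkenyl migrates far faster than alkyl), giving the ring-expanded ketone 2-(benzoyloxymethyl)-5-{[tert-butyl(dimethyl)silyl]oxy}cyclohex-3-en-1-one F5.
- Soft enolisation (TMSCl, NaI, Et3N, MeCN) gives the conjugated silyl dienol ether F6.
- Rubottom oxidation (DMDO, then mild acid) installs the tertiary hydroxyl and gives 6 together with its C1 epimer F7, which is removed by chromatography. Face selectivity here is expected to be modest, and this is the price of the fallback.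

**Step 6 (one-pot elimination and benzoate opening).** The risks are sluggish epoxide opening, benzoyl migration under basic conditions, or base-induced isomerisation of the epoxy enone. The fallback is stepwise, sets out from 7 and comes back at 9.
- HF·pyridine buffered with pyridine (THF, 0 °C) removes the silyl group to give the diol [(1S,2S,5S,6S)-2,5-dihydroxy-3-oxo-7-oxabicyclo[4.1.0]heptan-2-yl]methyl benzoate F8.
- MsCl/Et3N (CH2Cl2, −20 °C to rt) converts the secondary hydroxyl into the mesylate F9, which eliminates in the same flask to epoxy enone 8, now isolated.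
- 8 is opened with benzoic acid on a Ti(OiPr)4 template (CH2Cl2, rt). The titanium alkoxide of the tertiary hydroxyl activates the oxirane, and benzoate attacks the remote, allylic oxirane carbon with inversion, giving 9.

## Further compounds

F1 | step 3 | (1R,4S)-4-{[tert-butyl(dimethyl)silyl]oxy}-1-(1-ethoxyethenyl)cyclopent-2-en-1-ol | C=C(OCC)[C@]1(O)C=C[C@@H](O[Si](C)(C)C(C)(C)C)C1
F2 | step 3 | 1-[(1R,4S)-4-{[tert-butyl(dimethyl)silyl]oxy}-1-hydroxycyclopent-2-en-1-yl]ethan-1-one | CC(=O)[C@]1(O)C=C[C@@H](O[Si](C)(C)C(C)(C)C)C1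
F3 | step 4 | 2-hydroxy-2-[(1R,4S)-4-{[tert-butyl(dimethyl)silyl]oxy}-1-hydroxycyclopent-2-en-1-yl]ethyl benzoate (both side-chain carbinol epimers) | OC(COC(=O)c1ccccc1)[C@]1(O)C=C[C@@H](O[Si](C)(C)C(C)(C)C)C1
F4 | step 4 | 2-[(1R,4S)-4-{[tert-butyl(dimethyl)silyl]oxy}-1-hydroxycyclopent-2-en-1-yl]-2-(methanesulfonyloxy)ethyl benzoate (both epimers at the mesylate carbon) | CS(=O)(=O)OC(COC(=O)c1ccccc1)[C@]1(O)C=C[C@@H](O[Si](C)(C)C(C)(C)C)C1
F5 | step 4 | [(4S)-4-{[tert-butyl(dimethyl)silyl]oxy}-6-oxocyclohex-2-en-1-yl]methyl benzoate (both C1 epimers) | O=C1C[C@H](O[Si](C)(C)C(C)(C)C)C=CC1COC(=O)c1ccccc1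
F6 | step 4 | [(4S)-4-{[tert-butyl(dimethyl)silyl]oxy}-6-(trimethylsilyloxy)cyclohexa-1,5-dien-1-yl]methyl benzoate | C[Si](C)(C)OC1=C(COC(=O)c2ccccc2)C=C[C@@H](O[Si](C)(C)C(C)(C)C)C1
F7 | step 4 | [(1S,4S)-4-{[tert-butyl(dimethyl)silyl]oxy}-1-hydroxy-6-oxocyclohex-2-en-1-yl]methyl benzoate (C1 epimer of 6) | O=C1C[C@H](O[Si](C)(C)C(C)(C)C)C=C[C@]1(O)COC(=O)c1ccccc1
F8 | step 6 | [(1S,2S,5S,6S)-2,5-dihydroxy-3-oxo-7-oxabicyclo[4.1.0]heptan-2-yl]methyl benzoate | O=C1C[C@H](O)[C@@H]2O[C@@H]2[C@@]1(O)COC(=O)c1ccccc1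
F9 | step 6 | [(1S,2S,5S,6R)-2-hydroxy-5-(methanesulfonyloxy)-3-oxo-7-oxabicyclo[4.1.0]heptan-2-yl]methyl benzoate | O=C1C[C@H](OS(C)(=O)=O)[C@@H]2O[C@@H]2[C@@]1(O)COC(=O)c1ccccc1
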